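Ring A is disconnected at C2–C3 and C1–C10. Its C1–C2 ethano unit lies between an acyl-level carbon (C3, beside the gem-dimethyl C4) and the quaternary C10, which is α to a latent C9 ketone in ring B. A one-pot Michael–Michael–Dieckmann cascade therefore joins methyl isobutyrate (C3, C4), (5S,6R)-6-methylcarvone (ring B) and methyl acrylate (C1, C2): conjugate addition creates the C10 enolate regiospecifically, acrylate is attached at C10, and its enolate acylates at C3, closing ring A trans-fused. The carvone isopropenyl group at C7 controls C5 and C10 and is later excised to the C7–C8 alkene. The immediate precursor of the ring closure is a lithium enolate bearing both ester groups.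

Key step: step 2

Remark: drimane numbering is used throughout (carvone C1–C6 become C9, C10, C5, C6, C7, C8). The target belongs to the enantiomeric drimane series, (3R,5S,9R,10R), which is why (S)-carvone is chosen. The C8 methyl stereocentre of 3 and 7–12 is expected as an epimer mixture, is drawn as the likely major epimer, and is erased in step 5.

Step 1
Reactants: 1 (S)-(+)-carvone
Product: 3 (5S,6R)-6-methylcarvone, via carvone lithium dienolate 2 (not isolated)
Conditions: LiN(iPr)2 (LDA), THF, −78 °C; MeI, −78 → 0 °C
Reagents that add atoms: iodomethane, CI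
Why: Kinetic deprotonation at the α′-carbon (future C8) gives the cross-conjugated dienolate, and enolate alkylation with MeI should occur mainly anti to the isopropenyl group; the new centre is inconsequential because C8 becomes sp2 in step 5.

Step 2
Reactants: 3 (5S,6R)-6-methylcarvone; 4 methyl isobutyrate; 5 methyl acrylate
Product: 9 methyl (5R,7S,10R)-7-isopropenyl-3,9-dioxo-11-nordrimane-2-carboxylate, via methyl isobutyrate lithium enolate 6 (not isolated), via conjugate-adduct lithium enolate 7 (not isolated), via acrylate-adduct ester enolate 8 (not isolated)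
Conditions: 4, LiN(iPr)2 (LDA), THF, −78 °C; 3, DMPU, −78 → −20 °C; 5 (1.0 equiv), −78 °C → rt; aq. HCl
Reagents that add atoms: none
Why: LiN(iPr)2 converts 4 into enolate 6, which adds 1,4 to enone 3 (C4–C5 bond) to give the regiodefined C9–C10 enolate 7; 7 adds to the β-carbon of acrylate 5 (C1–C10 bond, quaternary C10), and the propanoate enolate 8 acylates itself at the isobutyrate ester carbonyl (C2–C3 bond) with loss of methoxide, the product being drained as its doubly stabilised β-keto ester enolate. The closest known reaction type is the Michael–Michael–ring-closure (MIMIRC) cascade, here terminated by a Dieckmann-type Claisen condensation (Michael–Dieckmann annulation). Ring A closes in a 6-exo-trig mode by attack of C2 on the ester carbon C3. C5 is set by axial conjugate addition anti to the C7 isopropenyl group, as in cuprate and enolate additions to carvone, and C10 by attack of acrylate on 7 anti to the bulky pseudoaxial C5 substituent (allylic 1,2-strain with the C10 methyl), which places the C10 methyl trans to H-5 and makes the ring fusion trans; the C2 centre is labile and is removed in step 3. The step needs 1,4- over 1,2-addition, C-alkylation at C10 and not at C8, and closure at C3: the hindered α,α-disubstituted enolate with DMPU and the reversibility of its 1,2-adduct favour conjugate addition, the enolate exists only at C10 because it is born by conjugate addition, and no enone remains that could capture 8 in a bridged double Michael reaction. Any Claisen product from the C8 enolate would be a non-enolisable 1,3-dicarbonyl that reverts under methoxide, so equilibration funnels material to 9.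

Step 3
Reactants: 9 methyl (5R,7S,10R)-7-isopropenyl-3,9-dioxo-11-nordrimane-2-carboxylate
Product: 10 (5R,7S,10R)-7-isopropenyl-11-nordrimane-3,9-dione
Conditions: LiCl, DMSO, H2O, 150 °C
Reagents that add atoms: none
Why: Krapcho dealkoxycarbonylation: chloride demethylates the β-keto ester and the carboxylate loses CO2, leaving the C3 ketone with C2 as CH2, while the hot, mildly basic medium should equilibrate C8 to the equatorial-methyl epimer.

Step 4
Reactants: 10 (5R,7S,10R)-7-isopropenyl-11-nordrimane-3,9-dione
Product: 11 (3R,5R,7S,10R)-3-hydroxy-7-isopropenyl-11-nordriman-9-one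
Conditions: NaBH4 (0.5 equiv), MeOH–CH2Cl2, −40 → −10 °C
Reagents that add atoms: none
Why: Chemoselective borohydride reduction: the C3 ketone is far more accessible than the C9 ketone (flanked by quaternary C10 and tertiary C8, screened by the axial isopropenyl group), and hydride should add axially from the face opposite the axial C4 and C10 methyl groups, giving the equatorial 3-alcohol cis to the C10 methyl (3R).

Step 5
Reactants: 11 (3R,5R,7S,10R)-3-hydroxy-7-isopropenyl-11-nordriman-9-one
Product: 13 (3R,5R,10R)-3-hydroxy-11-nordrim-7-en-9-one, via methoxy hydroperoxide 12 (not isolated)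
Conditions: O3, CH2Cl2–MeOH, −78 °C; then FeSO4·7H2O, Cu(OAc)2·H2O, MeOH, −20 °C → rt; DBU (cat.), CH2Cl2, rt
Reagents that add atoms: none
Why: Ozonolysis in methanol gives the α-methoxy hydroperoxide 12, FeSO4 cleaves its O–O bond, the alkoxy radical loses methyl acetate by β-scission, and Cu(OAc)2 oxidises the C7 radical to the alkene (dealkenylative fragmentation), the conjugated C7–C8 enone being favoured and any C6–C7 isomer converged by DBU; the auxiliary centres C7 and C8 disappear.

Step 6
Reactants: 13 (3R,5R,10R)-3-hydroxy-11-nordrim-7-en-9-one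
Product: 14 (3R,5S,10R)-drima-7,9(11)-dien-3-ol
Conditions: Ph3PCH3Br, KOtBu (excess), toluene, 100 °C
Reagents that add atoms: methyltriphenylphosphonium bromide, C[P+](c1ccccc1)(c1ccccc1)c1ccccc1.[Br-]
Why: Wittig methylenation with the ylide from Ph3PCH3Br and KOtBu at high temperature, conditions suited to hindered enolisable ketones; C9 is the only carbonyl present and the C3 alkoxide is a spectator.

Step 7
Reactants: 14 (3R,5S,10R)-drima-7,9(11)-dien-3-ol
Product: 16 (3R,5S,9R,10R)-drim-7-ene-3,11-diol, via bis-9-BBN adduct 15 (not isolated)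
Conditions: 9-BBN (2.5 equiv), THF, 0 °C → rt; then NaOH, H2O2, 0 °C → rt
Reagents that add atoms: hydrogen peroxide, OO
Why: Hydroboration–oxidation: 9-BBN places boron on the terminal C11 of the 1,1-disubstituted alkene (much faster than attack on the trisubstituted C7–C8 alkene) and delivers hydrogen to C9 from the face opposite the axial C10 methyl, so H-9 is trans and the CH2OH group cis to that methyl (9R), and oxidation retains configuration.

Step 8
Reactants: 16 (3R,5S,9R,10R)-drim-7-ene-3,11-diol; 17 umbelliferone (7-hydroxycoumarin)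
Product: 18 7-{[(3R,5S,9R,10R)-3-hydroxydrim-7-en-11-yl]oxy}-2H-chromen-2-one
Conditions: PPh3, DIAD, THF, 0 °C → rt
Reagents that add atoms: none
Why: Mitsunobu etherification: the acidic phenol displaces the primary C11 oxyphosphonium in an SN2 step, whereas the secondary C3 alcohol next to quaternary C4 is too hindered to compete, and no stereocentre is touched.

Step 9
Reactants: 18 7-{[(3R,5S,9R,10R)-3-hydroxydrim-7-en-11-yl]oxy}-2H-chromen-2-one
Product: 19 7-{[(3R,5S,9R,10R)-3-acetoxydrim-7-en-11-yl]oxy}-2H-chromen-2-one (CNP0224712.1)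
Conditions: Ac2O, pyridine, DMAP (cat.), CH2Cl2, rt
Reagents that add atoms: acetic anhydride, CC(=O)OC(C)=O
Why: DMAP-catalysed acylation of the hindered equatorial secondary alcohol proceeds with retention at C3 and completes the target.

Compound list
1 | (S)-(+)-carvone, (5S)-2-methyl-5-(prop-1-en-2-yl)cyclohex-2-en-1-one | CC1=CC[C@@H](CC1=O)C(C)=C | starting material
2 | lithium cross-conjugated dienolate of 1 (α′-enolate) | CC1=CC[C@@H](C=C1O[Li])C(C)=C | intermediate (not isolated)
3 | (5S,6R)-6-methylcarvone, (5S,6R)-2,6-dimethyl-5-(prop-1-en-2-yl)cyclohex-2-en-1-one (trans; 6-epimer carried along) | CC1=CC[C@@H]([C@@H](C)C1=O)C(C)=C | intermediate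
4 | methyl isobutyrate (methyl 2-methylpropanoate) | CC(C)C(=O)OC | starting material
5 | methyl acrylate | C=CC(=O)OC | starting material
6 | lithium enolate of methyl isobutyrate | CC(C)=C(OC)O[Li] | intermediate (not isolated)
7 | lithium 3-(1-methoxy-2-methyl-1-oxopropan-2-yl)-2,6-dimethyl-5-(prop-1-en-2-yl)cyclohex-1-en-1-olate (side chain trans to isopropenyl) | [Li]OC1=C(C)[C@@H](C(C)(C)C(=O)OC)C[C@H](C(C)=C)[C@H]1C | intermediate (not isolated)
8 | lithium ester enolate of methyl 3-[6-(1-methoxy-2-methyl-1-oxopropan-2-yl)-1,3-dimethyl-2-oxo-4-(prop-1-en-2-yl)cyclohexyl]propanoate (propanoate chain trans to the C5 side chain) | [Li]OC(OC)=CC[C@@]1(C)C(=O)[C@H](C)[C@@H](C(C)=C)C[C@@H]1C(C)(C)C(=O)OC | intermediate (not isolated)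
9 | methyl (5R,7S,10R)-7-isopropenyl-3,9-dioxo-11-nordrimane-2-carboxylate (trans-fused; C2 epimers and enol, drawn with equatorial ester) | O=C1[C@@H](C(=O)OC)C[C@@]2(C)C(=O)[C@@H](C)[C@@H](C(C)=C)C[C@@H]2C1(C)C | intermediate
10 | (5R,7S,10R)-7-isopropenyl-11-nordrimane-3,9-dione | O=C1CC[C@@]2(C)C(=O)[C@@H](C)[C@@H](C(C)=C)C[C@@H]2C1(C)C | intermediate
11 | (3R,5R,7S,10R)-3-hydroxy-7-isopropenyl-11-nordriman-9-one (3-OH equatorial, cis to C10 methyl) | O[C@@H]1CC[C@@]2(C)C(=O)[C@@H](C)[C@@H](C(C)=C)C[C@@H]2C1(C)C | intermediate
12 | (3R,5R,7S,10R)-7-(1-hydroperoxy-1-methoxyethyl)-3-hydroxy-11-nordriman-9-one (epimers at the peroxyketal carbon) | O[C@@H]1CC[C@@]2(C)C(=O)[C@@H](C)[C@@H](C(C)(OC)OO)C[C@@H]2C1(C)C | intermediate (not isolated)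
13 | (3R,5R,10R)-3-hydroxy-11-nordrim-7-en-9-one | O[C@@H]1CC[C@@]2(C)C(=O)C(C)=CC[C@@H]2C1(C)C | intermediate
14 | (3R,5S,10R)-drima-7,9(11)-dien-3-ol | O[C@@H]1CC[C@@]2(C)C(=C)C(C)=CC[C@@H]2C1(C)C | intermediate
15 | 11-(9-borabicyclo[3.3.1]nonan-9-yl)drim-7-en-3-yl 9-borabicyclo[3.3.1]nonan-9-yl ether (C-borane and O-borinate) | O(B1C2CCCC1CCC2)[C@@H]3CC[C@@]4(C)[C@H](CB5C6CCCC5CCC6)C(C)=CC[C@@H]4C3(C)C | intermediate (not isolated)
16 | (3R,5S,9R,10R)-drim-7-ene-3,11-diol | O[C@@H]1CC[C@@]2(C)[C@H](CO)C(C)=CC[C@@H]2C1(C)C | intermediate
17 | umbelliferone (7-hydroxy-2H-chromen-2-one) | Oc1ccc2ccc(=O)oc2c1 | starting material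
18 | 7-{[(3R,5S,9R,10R)-3-hydroxydrim-7-en-11-yl]oxy}-2H-chromen-2-one | O[C@@H]1CC[C@@]2(C)[C@H](COc3ccc4ccc(=O)oc4c3)C(C)=CC[C@@H]2C1(C)C | intermediate
19 | 7-{[(3R,5S,9R,10R)-3-acetoxydrim-7-en-11-yl]oxy}-2H-chromen-2-one | CC(=O)O[C@@H]1CC[C@@]2(C)[C@H](COc3ccc4ccc(=O)oc4c3)C(C)=CC[C@@H]2C1(C)C | target

Total step count: 9. Longest linear sequence: 9 steps, from (S)-carvone 1.

Steps most likely to fail

Step 2. The ester enolate may add 1,2 to the enone or simply deprotonate it, and acrylate may oligomerise anionically before the slow acylation at the hindered C3 ester closes the ring. The fallback sets out from 3 and separates only the C4–C5 bond formation. A Mukaiyama–Michael addition of commercial 1-methoxy-2-methyl-1-(trimethylsilyloxy)prop-1-ene (Ph3CClO4 cat., CH2Cl2, −78 °C) should give the isolable, regiodefined silyl enol ether methyl 2-[2,4-dimethyl-5-(prop-1-en-2-yl)-3-(trimethylsilyloxy)cyclohex-2-en-1-yl]-2-methylpropanoate F1. MeLi in THF at 0 °C then releases lithium enolate 7, where the route is rejoined; addition of 5 and Dieckmann closure to 9 still form C1–C10 and C2–C3 in one operation.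

Step 6. The basic ylide may enolise the hindered, cross-conjugated C9 ketone instead of adding to it. The fallback sets out from 13 and uses a Peterson olefination. Me3SiCH2Li with CeCl3 (THF, −78 °C), a weakly basic organocerium reagent, should add from the face opposite the C10 methyl to give the β-hydroxysilane 9-[(trimethylsilyl)methyl]-11-nordrim-7-ene-3,9-diol F2. KH in THF then effects syn-elimination, and the route is rejoined at 14.

Step 8. The activated homoallylic oxyphosphonium may eliminate toward diene 14 (H-9 is allylic), or substitution at the β-branched C11 may be too slow. The fallback sets out from 16 and avoids substitution at carbon altogether. A palladium-catalysed C–O cross-coupling with commercial 7-bromocoumarin ([Pd(allyl)Cl]2, RockPhos, Cs2CO3, toluene, 90 °C) lets the primary alkoxide attack an arylpalladium intermediate, the hindered C3 alcohol again being the slower partner. The route is rejoined at 18 and no new isolated compound arises.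

Further compounds
F1 | step 2 | methyl 2-[2,4-dimethyl-5-(prop-1-en-2-yl)-3-(trimethylsilyloxy)cyclohex-2-en-1-yl]-2-methylpropanoate | C[Si](C)(C)OC1=C(C)[C@@H](C(C)(C)C(=O)OC)C[C@H](C(C)=C)[C@H]1C
F2 | step 6 | 9-[(trimethylsilyl)methyl]-11-nordrim-7-ene-3,9-diol | O[C@@H]1CC[C@@]2(C)[C@@](O)(C[Si](C)(C)C)C(C)=CC[C@@H]2C1(C)C
F0 | step 8 | none | none
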